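**Strategy.** Everything rests on unfolding the A ring of the unchlorinated genistein half: ring atoms C4a, C5–C8 and C8a, with oxygens on C5, C7 and C8a and the C4 ketone on C4a, are a 2,4,6-trihydroxyphenyl ketone, i.e. a cyclised tetraketide. An intramolecular Claisen condensation forms C4a–C5 and delivers this ring with all three oxygens in one operation. Its precursor is a methyl 8-aryl-3,5,7-trioxooctanoate on a 2,2'-dimethoxybiaryl, made by cross-coupling two differentiated halves, whose other arm already is the regiodefined 3-chloro-2-hydroxy-4,6-dimethoxyphenyl deoxybenzoin. Double one-carbon annulation and demethylation finish the synthesis.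

Key step: step 9

Remark on the chemistry: the target has no stereocentre, and its biaryl axis carries only two ortho hydroxyls and rotates freely, so the compound is achiral and no stereocontrol is needed.

Step 1
Reactants: 1 3,5-dimethoxyphenol
Product: 2 2-chloro-3,5-dimethoxyphenol
Conditions: SO2Cl2 (1.0 equiv), CHCl3, 0 °C → rt; chromatography
Reagents that add atoms: sulfuryl chloride, O=S(=O)(Cl)Cl
Why: Electrophilic aromatic chlorination, in which the two equivalent positions ortho to the hydroxyl (each also para to a methoxyl) are statistically and electronically favoured over C4 in a non-polar medium, and the 4-chloro isomer should be separable on silica because only the 2-chloro isomer has an intramolecular O–H···Cl hydrogen bond.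

Step 2
Reactants: 2 2-chloro-3,5-dimethoxyphenol; 3 3-bromo-4-methoxyphenylacetic acid
Product: 4 2-(3-bromo-4-methoxyphenyl)-1-(3-chloro-2-hydroxy-4,6-dimethoxyphenyl)ethan-1-one
Conditions: BF3·OEt2 (neat, 8 equiv), 85 °C, 2 h; aq. NaOAc
Reagents that add atoms: none
Why: BF3-mediated Friedel–Crafts acylation (O-acylation/Fries pathway) puts the arylacetyl group ortho to the phenol, where the product is held as a BF2 chelate, which is the standard entry to 2-hydroxy-4,6-dimethoxydeoxybenzoins and leaves both aryl halides untouched.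

Step 3
Reactants: 3 3-bromo-4-methoxyphenylacetic acid
Product: 5 methyl 2-(3-bromo-4-methoxyphenyl)acetate
Conditions: MeOH, H2SO4 (cat.), reflux
Reagents that add atoms: methanol, CO
Why: Fischer esterification driven by methanol as solvent.

Step 4
Reactants: 5 methyl 2-(3-bromo-4-methoxyphenyl)acetate
Product: 6 methyl 2-[4-methoxy-3-(4,4,5,5-tetramethyl-1,3,2-dioxaborolan-2-yl)phenyl]acetate
Conditions: B2pin2 (1.1 equiv), Pd(dppf)Cl2 (3 mol%), KOAc (3 equiv), 1,4-dioxane, 90 °C
Reagents that add atoms: bis(pinacolato)diboron, CC1(C)OB(OC1(C)C)B1OC(C)(C)C(C)(C)O1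
Why: Miyaura borylation of an aryl bromide, with acetate as a base too weak to enolise the ester or to promote biaryl homocoupling.

Step 5
Reactants: 4 2-(3-bromo-4-methoxyphenyl)-1-(3-chloro-2-hydroxy-4,6-dimethoxyphenyl)ethan-1-one; 6 methyl 2-[4-methoxy-3-(4,4,5,5-tetramethyl-1,3,2-dioxaborolan-2-yl)phenyl]acetate
Product: 8 2-{5'-[2-(3-chloro-2-hydroxy-4,6-dimethoxyphenyl)-2-oxoethyl]-2',6-dimethoxy-[1,1'-biphenyl]-3-yl}acetic acid, via biaryl methyl ester 7 (not isolated)
Conditions: Pd(dppf)Cl2 (5 mol%), K2CO3 (4 equiv), 1,4-dioxane/H2O (4:1), 85 °C; then LiOH (aq.), MeOH, rt; 1 M HCl to pH 2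
Reagents that add atoms: lithium hydroxide, [Li+].[OH-]
Why: Suzuki–Miyaura coupling at the aryl bromide (the hindered, electron-rich aryl chloride should not undergo oxidative addition with this catalyst) followed by saponification in the same flask gives a biaryl whose two arms differ from the outset, so no statistical desymmetrisation is needed.

Step 6
Reactants: 9 methyl 3,5-dioxohexanoate
Product: 10 methyl 3-oxo-5-(trimethylsilyloxy)hex-4-enoate
Conditions: TMSCl (1.2 equiv), Et3N (1.3 equiv), hexane, rt; filtration under argon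
Reagents that add atoms: chlorotrimethylsilane, C[Si](C)(C)Cl
Why: Silyl enol ether formation by O-silylation of the enolised 1,3-diketone under soft enolisation; the regioisomeric 3-silyloxy enone and either double-bond geometry converge on the same triene in step 7.

Step 7
Reactants: 10 methyl 3-oxo-5-(trimethylsilyloxy)hex-4-enoate
Product: 12 1-methoxy-1,3,5-tris(trimethylsilyloxy)hexa-1,3,5-triene, via bis(silyl) dienoate 11 (not isolated)
Conditions: LDA (1.1 equiv), THF, −78 °C, then TMSCl (1.2 equiv); second LDA (1.1 equiv), −78 °C, then TMSCl (1.2 equiv); −78 → 0 °C; pentane, filtration; used crude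
Reagents that add atoms: chlorotrimethylsilane, C[Si](C)(C)Cl
Why: Two successive kinetic deprotonation/O-silylation cycles (first at C2, then at the terminal methyl), as in the preparation of 1,3-bis(silyloxy)butadienes, give the neutral equivalent of the tricarbonyl trianion.

Step 8
Reactants: 8 2-{5'-[2-(3-chloro-2-hydroxy-4,6-dimethoxyphenyl)-2-oxoethyl]-2',6-dimethoxy-[1,1'-biphenyl]-3-yl}acetic acid; 12 1-methoxy-1,3,5-tris(trimethylsilyloxy)hexa-1,3,5-triene
Product: 14 methyl 8-{5'-[2-(3-chloro-2-hydroxy-4,6-dimethoxyphenyl)-2-oxoethyl]-2',6-dimethoxy-[1,1'-biphenyl]-3-yl}-3,5,7-trioxooctanoate, via acid chloride 13 (not isolated)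
Conditions: (COCl)2 (1.5 equiv), DMF (cat.), CH2Cl2, 0 °C → rt, evaporate; 12 (2.5 equiv), CH2Cl2, −78 → −20 °C; cold 0.5 M HCl work-up; crude product used at once
Reagents that add atoms: none
Why: Mukaiyama-type C-acylation of the tris(silyl enol ether) at its terminal carbon by an acid chloride (the vinylogous counterpart of the γ-acylation of 1,3-bis(silyloxy)dienes) needs neither base nor strong Lewis acid, so the hydrogen-bonded, doubly flanked phenol and the deoxybenzoin methylene should be left alone, the surplus triene covers silyl transfer to that phenol, and the acidic quench avoids premature base-induced cyclisation of the triketo ester.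

Step 9
Reactants: 14 methyl 8-{5'-[2-(3-chloro-2-hydroxy-4,6-dimethoxyphenyl)-2-oxoethyl]-2',6-dimethoxy-[1,1'-biphenyl]-3-yl}-3,5,7-trioxooctanoate
Product: 15 1-(3-chloro-2-hydroxy-4,6-dimethoxyphenyl)-2-{2',6-dimethoxy-5'-[2-oxo-2-(2,4,6-trihydroxyphenyl)ethyl]-[1,1'-biphenyl]-3-yl}ethan-1-one
Conditions: Mg(OMe)2 (6 equiv), MeOH, rt → 45 °C; then cold 1 M HCl
Reagents that add atoms: none
Why: Magnesium methoxide turns the triketo ester into a chelated polyenolate in which C6, the carbon between the C5 and C7 ketones, attacks the C1 ester carbonyl, and loss of methoxide gives a 2-acylcyclohexane-1,3,5-trione that tautomerises irreversibly to the 2,4,6-trihydroxyphenyl ketone. This is an intramolecular Claisen (Dieckmann-type) condensation, the known base-mediated folding of 3,5,7-triketo esters to acylphloroglucinols. The one new ring closes in the 6-(enolexo)-exo-trig mode, the new bond being C6–C1 of the chain, which is C4a–C5 of the later isoflavone. No stereocentre is formed. The step needs Claisen folding to win over aldol closure of C2 onto the C7 ketone (a resorcylate), over lactonisation to a 4-hydroxy-2-pyrone and over reaction through the benzylic C8; the substrate should secure this because C6 is doubly activated while C8 is only singly activated, because magnesium ties the C5/C7 diketone into a chelate that lowers the electrophilicity of C7 while the ester stays free, and because methoxide in methanol makes solvent attack on the ester degenerate. The chlorinated deoxybenzoin is carried as an inert magnesium phenoxide chelate and has no electrophile within reach of a five- or six-membered closure.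

Step 10
Reactants: 15 1-(3-chloro-2-hydroxy-4,6-dimethoxyphenyl)-2-{2',6-dimethoxy-5'-[2-oxo-2-(2,4,6-trihydroxyphenyl)ethyl]-[1,1'-biphenyl]-3-yl}ethan-1-one
Product: 16 8-chloro-3-[5'-(5,7-dihydroxy-4-oxo-4H-chromen-3-yl)-2',6-dimethoxy-[1,1'-biphenyl]-3-yl]-5,7-dimethoxy-4H-chromen-4-one
Conditions: BF3·OEt2 (10 equiv), DMF, rt → 50 °C; MsCl (6 equiv) in DMF, 80 °C, 2 h; aq. NaOAc, 60 °C
Reagents that add atoms: N,N-dimethylformamide, CN(C)C=O
Why: Vilsmeier-type aminomethylenation of both BF2-chelated deoxybenzoin methylenes followed by oxa-6-endo-trig closure with loss of dimethylamine is the standard one-carbon isoflavone annulation and tolerates free phloroglucinol hydroxyls; the symmetric trihydroxy ring can close in only one way and the chlorinated ring has a single free hydroxyl, next to chlorine, so chlorine must end up at C8.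

Step 11
Reactants: 16 8-chloro-3-[5'-(5,7-dihydroxy-4-oxo-4H-chromen-3-yl)-2',6-dimethoxy-[1,1'-biphenyl]-3-yl]-5,7-dimethoxy-4H-chromen-4-one
Product: 17 Bisoflavolin N (8-chloro-3-[5'-(5,7-dihydroxy-4-oxo-4H-chromen-3-yl)-2',6-dihydroxy-[1,1'-biphenyl]-3-yl]-5,7-dihydroxy-4H-chromen-4-one)
Conditions: BBr3 (12 equiv), CH2Cl2, −78 °C → rt; MeOH, then H2O
Reagents that add atoms: none
Why: Lewis-acid-mediated cleavage of the four aryl methyl ethers (bromide attack on the O-methyl of each ArO(Me)·BBr2 adduct) should leave the isoflavone rings and the aryl chloride intact, and isomerisation of the 8-chloro to the 6-chloro ring of the Wessely–Moser type, which needs hot protic acid, is not expected.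

**Compound list**

1 | 3,5-dimethoxyphenol | COc1cc(O)cc(OC)c1 | starting material
2 | 2-chloro-3,5-dimethoxyphenol | COc1cc(O)c(Cl)c(OC)c1 | intermediate
3 | 3-bromo-4-methoxyphenylacetic acid | COc1ccc(CC(=O)O)cc1Br | starting material
4 | 2-(3-bromo-4-methoxyphenyl)-1-(3-chloro-2-hydroxy-4,6-dimethoxyphenyl)ethan-1-one | COc1ccc(CC(=O)c2c(O)c(Cl)c(OC)cc2OC)cc1Br | intermediate
5 | methyl 2-(3-bromo-4-methoxyphenyl)acetate | COC(=O)Cc1ccc(OC)c(Br)c1 | intermediate
6 | methyl 2-[4-methoxy-3-(4,4,5,5-tetramethyl-1,3,2-dioxaborolan-2-yl)phenyl]acetate | COC(=O)Cc1ccc(OC)c(B2OC(C)(C)C(C)(C)O2)c1 | intermediate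
7 | methyl 2-{5'-[2-(3-chloro-2-hydroxy-4,6-dimethoxyphenyl)-2-oxoethyl]-2',6-dimethoxy-[1,1'-biphenyl]-3-yl}acetate | COC(=O)Cc1ccc(OC)c(-c2cc(CC(=O)c3c(O)c(Cl)c(OC)cc3OC)ccc2OC)c1 | intermediate (not isolated)
8 | 2-{5'-[2-(3-chloro-2-hydroxy-4,6-dimethoxyphenyl)-2-oxoethyl]-2',6-dimethoxy-[1,1'-biphenyl]-3-yl}acetic acid | OC(=O)Cc1ccc(OC)c(-c2cc(CC(=O)c3c(O)c(Cl)c(OC)cc3OC)ccc2OC)c1 | intermediate
9 | methyl 3,5-dioxohexanoate | COC(=O)CC(=O)CC(C)=O | starting material
10 | methyl 3-oxo-5-(trimethylsilyloxy)hex-4-enoate (double-bond geometry not controlled and without consequence) | COC(=O)CC(=O)C=C(C)O[Si](C)(C)C | intermediate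
11 | methyl 3,5-bis(trimethylsilyloxy)hexa-2,4-dienoate (geometry without consequence) | COC(=O)C=C(O[Si](C)(C)C)C=C(C)O[Si](C)(C)C | intermediate (not isolated)
12 | 1-methoxy-1,3,5-tris(trimethylsilyloxy)hexa-1,3,5-triene (geometry without consequence) | COC(O[Si](C)(C)C)=CC(O[Si](C)(C)C)=CC(=C)O[Si](C)(C)C | intermediate
13 | 2-{5'-[2-(3-chloro-2-hydroxy-4,6-dimethoxyphenyl)-2-oxoethyl]-2',6-dimethoxy-[1,1'-biphenyl]-3-yl}acetyl chloride | O=C(Cl)Cc1ccc(OC)c(-c2cc(CC(=O)c3c(O)c(Cl)c(OC)cc3OC)ccc2OC)c1 | intermediate (not isolated)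
14 | methyl 8-{5'-[2-(3-chloro-2-hydroxy-4,6-dimethoxyphenyl)-2-oxoethyl]-2',6-dimethoxy-[1,1'-biphenyl]-3-yl}-3,5,7-trioxooctanoate (drawn as the triketo tautomer) | COC(=O)CC(=O)CC(=O)CC(=O)Cc1ccc(OC)c(-c2cc(CC(=O)c3c(O)c(Cl)c(OC)cc3OC)ccc2OC)c1 | intermediate
15 | 1-(3-chloro-2-hydroxy-4,6-dimethoxyphenyl)-2-{2',6-dimethoxy-5'-[2-oxo-2-(2,4,6-trihydroxyphenyl)ethyl]-[1,1'-biphenyl]-3-yl}ethan-1-one | O=C(Cc1ccc(OC)c(-c2cc(CC(=O)c3c(O)c(Cl)c(OC)cc3OC)ccc2OC)c1)c1c(O)cc(O)cc1O | intermediate
16 | 8-chloro-3-[5'-(5,7-dihydroxy-4-oxo-4H-chromen-3-yl)-2',6-dimethoxy-[1,1'-biphenyl]-3-yl]-5,7-dimethoxy-4H-chromen-4-one | O=c1c(-c2ccc(OC)c(-c3cc(-c4coc5c(Cl)c(OC)cc(OC)c5c4=O)ccc3OC)c2)coc2cc(O)cc(O)c12 | intermediate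
17 | Bisoflavolin N | O=c1c(-c2ccc(O)c(-c3cc(-c4coc5c(Cl)c(O)cc(O)c5c4=O)ccc3O)c2)coc2cc(O)cc(O)c12 | target

**Step count**

Total step count: 11. Longest linear sequence: 7 steps (steps 1, 2, 5, 8, 9, 10, 11).

**Steps most likely to fail**

Step 9 (key step): the chain may fold in the wrong mode, by aldol closure of C2 onto the C7 ketone or by O-acylation to a 4-hydroxy-2-pyrone, or it may be cut by retro-Claisen cleavage in methanolic base. The fallback gives up the polyketide folding and makes the trihydroxyphenyl ketone by Friedel–Crafts acylation. It sets out from acid 8, which is heated with phloroglucinol (3 equiv) in BF3·OEt2 at 85 °C; after aqueous sodium acetate this should give 15 directly, where it rejoins the route before step 10. Steps 6 to 9 are then not needed, and this detour makes no new compound (none, F0).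

Step 8: the silyl nucleophile may be lost by proton and silyl transfer to the free phenol, acylation may take place on oxygen or at an internal carbon of the triene, and the triketo ester may cyclise or decompose during isolation. The fallback replaces the silyl enol ether route by polyanion acylation. It sets out from ester 7, isolated after the cross-coupling of step 5 by leaving out the hydroxide treatment, and from 9. LDA (3.1 equiv, THF, 0 °C) converts 9 into the trilithium trienolate of methyl 3,5-dioxohexanoate F1. F1 is used in about fivefold excess so that it first removes the phenolic and deoxybenzoin protons of 7; it should then attack the methyl ester of 7 through its terminal carbon (−20 → 0 °C). A quench into cold dilute HCl returns to the route at 14.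

Step 1: regiocontrol may be poor, with chlorination para to the hydroxyl or double chlorination consuming material. The fallback uses directed ortho-metalation in place of electrophilic chlorination. It sets out from 1, which is carbamoylated (ClCONEt2, K2CO3, MeCN, reflux) to 3,5-dimethoxyphenyl N,N-diethylcarbamate F2. s-BuLi/TMEDA (THF, −78 °C) should lithiate F2 between the carbamate and a methoxyl, and a cold quench with C2Cl6 gives 2-chloro-3,5-dimethoxyphenyl N,N-diethylcarbamate F3. Hydrolysis (NaOH, EtOH, reflux) returns to the route at 2.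

Further compounds
F0 | step 9 | none | none
F1 | step 8 | trilithium trienolate of methyl 3,5-dioxohexanoate | [Li+].[Li+].[Li+].C=C([O-])C=C([O-])C=C([O-])OC
F2 | step 1 | 3,5-dimethoxyphenyl N,N-diethylcarbamate | CCN(CC)C(=O)Oc1cc(OC)cc(OC)c1
F3 | step 1 | 2-chloro-3,5-dimethoxyphenyl N,N-diethylcarbamate | CCN(CC)C(=O)Oc1cc(OC)cc(OC)c1Cl
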